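**Strategy.** Everything rests on opening the cyclohexene ring (C1, C7 to C11 of the 3-oxatricyclo[5.4.0.0^2,5]undecene core) across C9–C10 and C1–C11. Its only C=C, the tetrasubstituted C7=C8 bond that is exocyclic to the cyclopentane, is a Diels–Alder retron. The precursor is a 2-substituted 1,3-diene that already holds the cis-fused β-lactone, the cyclopentene and the trimethylcyclohexane; acrolein is the partner. One operation closes the last ring, fixes the alkene position, sets C1 from the convex face of the lactone bicycle and, after enolisation in the same flask, funnels both C11 epimers into the equatorial aldehyde.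

Key step: step 7

Locants: cyclohexene = C1, C7, C8, C9, C10, C11; cyclopentane = C1, C2, C5, C6, C7; β-lactone = C2, O3, C4, C5; C1' is the quaternary carbon of the trimethylcyclohexyl group.

Assumption on catalyst sense: the carbene ligand of step 2 and the cinchona catalyst of step 5 each exist in both mirror-image or pseudo-enantiomeric forms, and the form that gives the drawn configuration is meant (O-trimethylsilylquinidine is written for step 5; its quinine analogue gives the antipodal lactone).

Assumption on C11: the epimer with the equatorial formyl group (trans to C2) is taken to be the more stable one.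

Step 1
Reactants: 1 tert-butyldimethyl(pent-4-yn-1-yloxy)silane; 2 3-ethoxycyclohex-2-en-1-one
Product: 5 3-{5-[(tert-butyldimethylsilyl)oxy]pent-1-yn-1-yl}cyclohex-2-en-1-one, via lithium acetylide 3 (not isolated), via carbinol adduct 4 (not isolated)
Conditions: n-BuLi, THF, −78 °C; then 2, −78 to 0 °C; then 1 M aq HCl, 0 °C
Reagents that add atoms: water, O (supplies the new ketone oxygen in the acidic transposition)
Why: Stork–Danheiser alkynylation: 1,2-addition of the acetylide to the vinylogous ester and acid-mediated hydrolytic transposition should give the 3-alkynyl enone; no stereocentre is formed.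

Step 2
Reactants: 5 3-{5-[(tert-butyldimethylsilyl)oxy]pent-1-yn-1-yl}cyclohex-2-en-1-one
Product: 6 (3R)-3-methyl-3-{5-[(tert-butyldimethylsilyl)oxy]pent-1-yn-1-yl}cyclohexan-1-one
Conditions: MeMgBr, Cu(OTf)2 (cat.), chiral N-mesityl hydroxyalkyl imidazolinium salt (carbene precursor, cat.), Et2O, 0 °C; aq NH4Cl
Reagents that add atoms: methylmagnesium bromide, C[Mg]Br
Why: Copper–carbene-catalysed asymmetric conjugate addition of the Grignard reagent to the cyclic enynone should go 1,4 rather than 1,6 and create the quaternary centre C1', whose (R) configuration is set by the chiral ligand.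

Step 3
Reactants: 6 (3R)-3-methyl-3-{5-[(tert-butyldimethylsilyl)oxy]pent-1-yn-1-yl}cyclohexan-1-one
Product: 7 tert-butyldimethyl({5-[(1R)-1,3,3-trimethylcyclohexyl]pent-4-yn-1-yl}oxy)silane
Conditions: Me2Zn, TiCl4, CH2Cl2, −30 °C (forms Me2TiCl2); then 6, −30 °C to rt
Reagents that add atoms: dimethyltitanium dichloride, C[Ti](C)(Cl)Cl (made in the flask from dimethylzinc, C[Zn]C, and TiCl4, Cl[Ti](Cl)(Cl)Cl)
Why: Reetz geminal dimethylation: methyl addition to the ketone, ionisation of the tertiary titanium alkoxide and a second methyl transfer should turn C=O directly into CMe2 without touching the remote quaternary centre or the alkyne.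

Step 4
Reactants: 7 tert-butyldimethyl({5-[(1R)-1,3,3-trimethylcyclohexyl]pent-4-yn-1-yl}oxy)silane
Product: 10 5-[(1R)-1,3,3-trimethylcyclohexyl]pent-4-ynoic acid, via primary alcohol 8 (not isolated), via aldehyde 9 (not isolated)
Conditions: CrO3, H2SO4, H2O, acetone, 0 °C to rt
Reagents that add atoms: water, O
Why: Jones oxidation: the acidic medium should cleave the primary silyl ether and oxidise the freed alcohol through the aldehyde hydrate to the acid in one operation, the internal alkyne and C1' being inert.

Step 5
Reactants: 10 5-[(1R)-1,3,3-trimethylcyclohexyl]pent-4-ynoic acid; 11 acrolein (prop-2-enal)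
Product: 14 (3S,4R)-4-ethenyl-3-{3-[(1R)-1,3,3-trimethylcyclohexyl]prop-2-yn-1-yl}oxetan-2-one, via acid chloride 12 (not isolated), via ketene 13 (not isolated)
Conditions: (COCl)2, DMF (cat.), CH2Cl2, rt, then evaporate; 11, O-trimethylsilylquinidine (10 mol %), LiClO4, iPr2NEt, CH2Cl2/Et2O, −78 °C
Reagents that add atoms: none
Why: Catalytic asymmetric acyl halide–aldehyde cyclocondensation (formal ketene–aldehyde [2+2]): the alkaloid-bound ammonium enolate of the ketene should add to LiClO4-activated acrolein through a closed aldol transition state and lactonise to the cis-3,4-disubstituted β-lactone, both new stereocentres being set by the catalyst.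

Step 6
Reactants: 14 (3S,4R)-4-ethenyl-3-{3-[(1R)-1,3,3-trimethylcyclohexyl]prop-2-yn-1-yl}oxetan-2-one
Product: 15 (1S,5R)-3-{1-[(1R)-1,3,3-trimethylcyclohexyl]ethenyl}-6-oxabicyclo[3.2.0]hept-3-en-7-one
Conditions: second-generation Grubbs catalyst, (H2IMes)(PCy3)Cl2Ru=CHPh (10 mol %), ethylene (1 atm), toluene, 80 °C
Reagents that add atoms: none
Why: Ring-closing enyne metathesis in the exo mode should close the cyclopentene and deliver the 2-substituted 1,3-diene with the lactone stereocentres untouched, ethylene keeping the ruthenium methylidene available so that the carbene forms at the less hindered alkyne carbon.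

Step 7
Reactants: 15 (1S,5R)-3-{1-[(1R)-1,3,3-trimethylcyclohexyl]ethenyl}-6-oxabicyclo[3.2.0]hept-3-en-7-one; 11 acrolein (prop-2-enal)
Product: 17 (1S,2R,5S,11R)-4-oxo-8-[(1R)-1,3,3-trimethylcyclohexyl]-3-oxatricyclo[5.4.0.0^2,5]undec-7-ene-11-carbaldehyde, via C11-epimeric aldehyde 16 (not isolated)
Conditions: 11 (excess), BHT (cat.), toluene, sealed tube, 90 °C; evaporate; DBU (0.2 equiv), CH2Cl2, 0 °C to rt
Reagents that add atoms: none
Why: Intermolecular normal-demand Diels–Alder reaction: a concerted, asynchronous suprafacial [4+2] addition of acrolein across C9 and C1 of the diene forms the C9–C10 and C1–C11 bonds and leaves the tetrasubstituted C7=C8 alkene exactly where the target has it. The closest known reaction type is the Diels–Alder reaction of 1-vinylcycloalkenes with acrolein or acrylates. The cyclohexene is closed as a [4+2] annulation onto the preformed cyclopentene, both new bonds forming on the same face of the diene. C1 is controlled by the cis-fused β-lactone, which blocks the concave face so that acrolein adds anti to O3; C11 is first set by the endo/exo preference and then corrected by DBU-mediated enolisation, which should funnel both epimers to the isomer with the equatorial formyl group trans to C2. The step needs regioselectivity (the formyl-bearing carbon bonded to C1), which the alkyl substituents at C1 and C8 secure by placing the largest HOMO coefficient on the unsubstituted C9 terminus that bonds to the acrolein β-carbon. The ring-constrained cyclopentene should keep the s-cis diene reachable despite the quaternary substituent at C8, and neutral thermal conditions spare the allylic β-lactone.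

Step 8
Reactants: 17 (1S,2R,5S,11R)-4-oxo-8-[(1R)-1,3,3-trimethylcyclohexyl]-3-oxatricyclo[5.4.0.0^2,5]undec-7-ene-11-carbaldehyde
Product: 18 (1S,2R,5S,11R)-11-(hydroxymethyl)-8-[(1R)-1,3,3-trimethylcyclohexyl]-3-oxatricyclo[5.4.0.0^2,5]undec-7-en-4-one
Conditions: NaBH4, THF/MeOH, −78 °C; AcOH quench
Reagents that add atoms: none
Why: Chemoselective hydride reduction: at low temperature NaBH4 should reduce the aldehyde far faster than the strained lactone, and no stereocentre is touched.

Step 9
Reactants: 18 (1S,2R,5S,11R)-11-(hydroxymethyl)-8-[(1R)-1,3,3-trimethylcyclohexyl]-3-oxatricyclo[5.4.0.0^2,5]undec-7-en-4-one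
Product: 19 [(1S,2R,5S,11R)-4-oxo-8-[(1R)-1,3,3-trimethylcyclohexyl]-3-oxatricyclo[5.4.0.0^2,5]undec-7-en-11-yl]methyl butanoate
Conditions: butanoyl chloride, pyridine, CH2Cl2, 0 °C
Reagents that add atoms: butanoyl chloride, CCCC(=O)Cl
Why: Acylation of the primary alcohol by nucleophilic acyl substitution should install the butanoate, the β-lactone being inert to pyridine at 0 °C.

**Compound list**

1 | tert-butyldimethyl(pent-4-yn-1-yloxy)silane | C#CCCCO[Si](C)(C)C(C)(C)C | starting material
2 | 3-ethoxycyclohex-2-en-1-one | CCOC1=CC(=O)CCC1 | starting material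
3 | {5-[(tert-butyldimethylsilyl)oxy]pent-1-yn-1-yl}lithium | [Li]C#CCCCO[Si](C)(C)C(C)(C)C | intermediate (not isolated)
4 | 3-ethoxy-1-{5-[(tert-butyldimethylsilyl)oxy]pent-1-yn-1-yl}cyclohex-2-en-1-ol (both enantiomers) | CCOC1=CC(O)(C#CCCCO[Si](C)(C)C(C)(C)C)CCC1 | intermediate (not isolated)
5 | 3-{5-[(tert-butyldimethylsilyl)oxy]pent-1-yn-1-yl}cyclohex-2-en-1-one | CC(C)(C)[Si](C)(C)OCCCC#CC1=CC(=O)CCC1 | intermediate
6 | (3R)-3-methyl-3-{5-[(tert-butyldimethylsilyl)oxy]pent-1-yn-1-yl}cyclohexan-1-one | CC(C)(C)[Si](C)(C)OCCCC#C[C@]1(C)CCCC(=O)C1 | intermediate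
7 | tert-butyldimethyl({5-[(1R)-1,3,3-trimethylcyclohexyl]pent-4-yn-1-yl}oxy)silane | CC(C)(C)[Si](C)(C)OCCCC#C[C@]1(C)CCCC(C)(C)C1 | intermediate
8 | 5-[(1R)-1,3,3-trimethylcyclohexyl]pent-4-yn-1-ol | OCCCC#C[C@]1(C)CCCC(C)(C)C1 | intermediate (not isolated)
9 | 5-[(1R)-1,3,3-trimethylcyclohexyl]pent-4-ynal | O=CCCC#C[C@]1(C)CCCC(C)(C)C1 | intermediate (not isolated)
10 | 5-[(1R)-1,3,3-trimethylcyclohexyl]pent-4-ynoic acid | OC(=O)CCC#C[C@]1(C)CCCC(C)(C)C1 | intermediate
11 | acrolein (prop-2-enal) | C=CC=O | starting material
12 | 5-[(1R)-1,3,3-trimethylcyclohexyl]pent-4-ynoyl chloride | ClC(=O)CCC#C[C@]1(C)CCCC(C)(C)C1 | intermediate (not isolated)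
13 | 5-[(1R)-1,3,3-trimethylcyclohexyl]pent-1-en-4-yn-1-one (ketene) | O=C=CCC#C[C@]1(C)CCCC(C)(C)C1 | intermediate (not isolated)
14 | (3S,4R)-4-ethenyl-3-{3-[(1R)-1,3,3-trimethylcyclohexyl]prop-2-yn-1-yl}oxetan-2-one | C=C[C@H]1OC(=O)[C@H]1CC#C[C@]2(C)CCCC(C)(C)C2 | intermediate
15 | (1S,5R)-3-{1-[(1R)-1,3,3-trimethylcyclohexyl]ethenyl}-6-oxabicyclo[3.2.0]hept-3-en-7-one | C=C(C1=C[C@H]2OC(=O)[C@H]2C1)[C@]1(C)CCCC(C)(C)C1 | intermediate
16 | (1S,2R,5S,11S)-4-oxo-8-[(1R)-1,3,3-trimethylcyclohexyl]-3-oxatricyclo[5.4.0.0^2,5]undec-7-ene-11-carbaldehyde (formyl cis to C2) | O=C[C@H]1CCC([C@]2(C)CCCC(C)(C)C2)=C2C[C@@H]3C(=O)O[C@@H]3[C@H]21 | intermediate (not isolated)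
17 | (1S,2R,5S,11R)-4-oxo-8-[(1R)-1,3,3-trimethylcyclohexyl]-3-oxatricyclo[5.4.0.0^2,5]undec-7-ene-11-carbaldehyde | O=C[C@@H]1CCC([C@]2(C)CCCC(C)(C)C2)=C2C[C@@H]3C(=O)O[C@@H]3[C@H]21 | intermediate
18 | (1S,2R,5S,11R)-11-(hydroxymethyl)-8-[(1R)-1,3,3-trimethylcyclohexyl]-3-oxatricyclo[5.4.0.0^2,5]undec-7-en-4-one | OC[C@@H]1CCC([C@]2(C)CCCC(C)(C)C2)=C2C[C@@H]3C(=O)O[C@@H]3[C@H]21 | intermediate
19 | [(1S,2R,5S,11R)-4-oxo-8-[(1R)-1,3,3-trimethylcyclohexyl]-3-oxatricyclo[5.4.0.0^2,5]undec-7-en-11-yl]methyl butanoate | CCCC(=O)OC[C@@H]1CCC([C@]2(C)CCCC(C)(C)C2)=C2C[C@@H]3C(=O)O[C@@H]3[C@H]21 | target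

**Step count.** Total: 9 steps. Longest linear sequence: 9 steps (from 1).

**Steps most likely to fail**

Step 6 (enyne metathesis). Carbene transfer to the alkyne may stall because the alkyne carbon next to the quaternary cyclohexane carbon is shielded, so that oligomerisation through the vinyl group or ring closure in the endo sense takes over. Fallback: setting out from 14, the same skeletal reorganisation is carried out without a metal carbene, by electrophilic activation of the alkyne with PtCl2 (5 mol %, toluene, 80 °C). Divalent platinum acts as a π-acid: 5-exo attack of the vinyl group gives a cyclopropyl platinum carbene that rearranges to the formal metathesis product. This should be much less sensitive to the size of the alkyne substituent. It rejoins the route at 15 and needs no new compound (entry F0).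

Step 7 (Diels–Alder reaction and equilibration). The cycloaddition may be too slow because the diene must reach its s-cis conformer against the quaternary substituent at C8, which leaves room for polymerisation of acrolein or thermal opening of the allylic lactone. Equilibration at C11 may also stay incomplete, in which case the minor epimer is separated and resubmitted to DBU. Fallback: setting out from 15, the more electrophilic prop-2-enoyl chloride serves as the 2π partner at ambient temperature in CH2Cl2 and should give the tricyclic acid chloride F1 together with its C11 epimer. LiAlH(OtBu)3 in THF at −78 °C then reduces the acid chloride to the aldehyde, and the route is rejoined at 16, which DBU converts into 17 as in step 7.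

Step 5 (ketene–aldehyde cyclocondensation). The enal may be consumed by amine-induced conjugate addition or polymerisation, or react too slowly with the ammonium enolate, and the cis selectivity may erode. Fallback: setting out from 10, the acid is activated with pivaloyl chloride and Et3N and coupled with lithiated (4S)-4-benzyl-1,3-oxazolidin-2-one to the imide F2. The boron-mediated Evans syn aldol reaction with acrolein (Bu2BOTf, iPr2NEt, CH2Cl2, −78 °C) should give the syn adduct F3. LiOH/H2O2 releases the β-hydroxy acid F4, and carboxyl activation with benzenesulfonyl chloride in pyridine at 0 °C closes the lactone with retention at the carbinol carbon, rejoining the route at 14.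

Further compounds
F0 | step 6 | none | none
F1 | step 7 | (1S,2R,5S,11S)-4-oxo-8-[(1R)-1,3,3-trimethylcyclohexyl]-3-oxatricyclo[5.4.0.0^2,5]undec-7-ene-11-carbonyl chloride | ClC(=O)[C@H]1CCC([C@]2(C)CCCC(C)(C)C2)=C2C[C@@H]3C(=O)O[C@@H]3[C@H]21
F2 | step 5 | (4S)-4-benzyl-3-{5-[(1R)-1,3,3-trimethylcyclohexyl]pent-4-ynoyl}-1,3-oxazolidin-2-one | O=C(CCC#C[C@]1(C)CCCC(C)(C)C1)N1[C@@H](Cc2ccccc2)COC1=O
F3 | step 5 | (4S)-4-benzyl-3-[(2S,3R)-3-hydroxy-2-{3-[(1R)-1,3,3-trimethylcyclohexyl]prop-2-yn-1-yl}pent-4-enoyl]-1,3-oxazolidin-2-one | C=C[C@@H](O)[C@H](CC#C[C@]1(C)CCCC(C)(C)C1)C(=O)N1[C@@H](Cc2ccccc2)COC1=O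
F4 | step 5 | (2S,3R)-3-hydroxy-2-{3-[(1R)-1,3,3-trimethylcyclohexyl]prop-2-yn-1-yl}pent-4-enoic acid | C=C[C@@H](O)[C@H](CC#C[C@]1(C)CCCC(C)(C)C1)C(=O)O
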